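The synthesis rests on the bond between the benzene ring carbon ortho to the phenolic OH and the ketone carbon of the C8 trienoyl chain. The key step exploits the ortho-hydroxyaryl ketone motif, O–C(ring)–C(ring)–C(=O): the phenol oxygen serves as a temporary tether. The complete (2E,4Z,6Z)-trienoic acid fragment is esterified onto an ortho-iodophenol that already carries the (R)-side chain. Iodine–lithium exchange at −100 °C then triggers an anionic Fries-type 1,3 O→C acyl shift. One operation forges the aryl–carbonyl bond, liberates the phenol and should leave all four alkenes and the stereocentre untouched. The precursor is an iodoaryl trienoate ester.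

Key step: step 12

In step 3 the ligand enantiomer is chosen to deliver the (R) centre with the (E)-alkenol.

Step 1
Reactants: 1 4-methoxyphenol
Product: 2 1-methoxy-4-(methoxymethoxy)benzene
Conditions: MOMCl, i-Pr2NEt, CH2Cl2, 0 °C → rt
Reagents that add atoms: chloromethyl methyl ether COCCl
Why: Williamson-type O-alkylation of the phenol with the reactive chloromethyl ether installs an acetal that directs the next metalation and forms no stereocentre.

Step 2
Reactants: 2 1-methoxy-4-(methoxymethoxy)benzene
Product: 5 [5-methoxy-2-(methoxymethoxy)phenyl]boronic acid, via aryllithium 3 (not isolated), via lithium aryltrimethoxyborate 4 (not isolated)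
Conditions: n-BuLi, TMEDA, THF, 0 °C; B(OMe)3, −78 °C → rt; aq NH4Cl
Reagents that add atoms: trimethyl borate COB(OC)OC; water O
Why: Directed ortho-metalation, in which the methoxymethoxy group out-directs methoxy so that lithiation and borylation occur at the carbon next to it, followed by mild hydrolysis that leaves the acetal intact.

Step 3
Reactants: 5 [5-methoxy-2-(methoxymethoxy)phenyl]boronic acid (excess); 6 (E)-pent-3-en-1-ol
Product: 7 (4R)-4-[5-methoxy-2-(methoxymethoxy)phenyl]pentanal
Conditions: Pd(MeCN)2(OTs)2 (6 mol %), Cu(OTf)2 (6 mol %), enantiopure 4-tert-butyl-2-[5-(trifluoromethyl)pyridin-2-yl]-4,5-dihydrooxazole (13 mol %), 3 Å molecular sieves, O2 (1 atm), DMF, rt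
Reagents that add atoms: none
Why: Enantioselective redox-relay oxidative Heck arylation, in which the aryl–palladium species (divalent palladium) inserts the alkene with aryl going to C4 remote from the hydroxyl, palladium migrates along the chain by β-hydride elimination and reinsertion and leaves as the aldehyde, and the chiral pyridine–oxazoline ligand selects the alkene face and so sets the (R) benzylic centre.

Step 4
Reactants: 7 (4R)-4-[5-methoxy-2-(methoxymethoxy)phenyl]pentanal; 8 tert-butyl (triphenylphosphoranylidene)acetate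
Product: 9 tert-butyl (2E,6R)-6-[5-methoxy-2-(methoxymethoxy)phenyl]hept-2-enoate
Conditions: CH2Cl2, rt
Reagents that add atoms: none
Why: Wittig olefination with a stabilised ylide should give the (E)-enoate, and the stereocentre is γ to the aldehyde and cannot epimerise.

Step 5
Reactants: 9 tert-butyl (2E,6R)-6-[5-methoxy-2-(methoxymethoxy)phenyl]hept-2-enoate
Product: 10 tert-butyl (2E,6R)-6-(2-hydroxy-5-methoxyphenyl)hept-2-enoate
Conditions: TsOH·H2O (10 mol %), MeOH, 40 °C
Reagents that add atoms: none
Why: Acid-catalysed acetal exchange removes the phenolic methoxymethyl group as dimethoxymethane under conditions too mild to ionise the tert-butyl ester.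

Step 6
Reactants: 10 tert-butyl (2E,6R)-6-(2-hydroxy-5-methoxyphenyl)hept-2-enoate
Product: 11 tert-butyl (2E,6R)-6-(2-hydroxy-3-iodo-5-methoxyphenyl)hept-2-enoate
Conditions: NIS, TsOH·H2O (10 mol %), MeCN, 0 °C
Reagents that add atoms: N-iodosuccinimide O=C1CCC(=O)N1I
Why: Electrophilic aromatic iodination, in which the free OH is the strongest director and its para position and one ortho position are blocked, so iodine should enter the remaining ortho carbon while the electron-poor enoate stays inert.

Step 7
Reactants: 12 furan (solvent, excess); 13 ethyl diazoacetate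
Product: 15 ethyl (2E,4Z)-6-oxohexa-2,4-dienoate, via cyclopropane adduct 14 (not isolated)
Conditions: Rh2(OAc)4 (0.5 mol %), neat furan, slow addition of 13, rt; then CH2Cl2, 40 °C
Reagents that add atoms: none
Why: Rhodium-carbenoid cyclopropanation of furan followed by ring opening of the donor–acceptor cyclopropane 14 (furan unravelling), in which the Z alkene is the former furan C3–C4 bond held cis by the ring and the new alkene next to the ester forms E.

Step 8
Reactants: 16 diphenyl phosphite; 17 tert-butyl bromoacetate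
Product: 18 tert-butyl (diphenoxyphosphoryl)acetate
Conditions: Et3N, CH2Cl2, 0 °C → rt
Reagents that add atoms: none
Why: Michaelis–Becker-type P-alkylation of the diaryl phosphite with the bromoacetate gives the diaryl phosphonoacetate needed for Z-selective olefination.

Step 9
Reactants: 15 ethyl (2E,4Z)-6-oxohexa-2,4-dienoate; 18 tert-butyl (diphenoxyphosphoryl)acetate
Product: 20 1-tert-butyl 8-ethyl (2Z,4Z,6E)-octa-2,4,6-trienedioate, via sodium phosphonate 19 (not isolated)
Conditions: NaH, THF, 0 °C; then 15, −78 → −40 °C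
Reagents that add atoms: none
Why: Z-selective Horner–Wadsworth–Emmons olefination, in which the electron-poor aryloxy groups on phosphorus make elimination from the kinetically formed adduct fast and so should give the (Z)-enoate, while the low temperature keeps the existing Z alkene intact.

Step 10
Reactants: 20 1-tert-butyl 8-ethyl (2Z,4Z,6E)-octa-2,4,6-trienedioate
Product: 22 (2E,4Z,6Z)-8-tert-butoxy-8-oxoocta-2,4,6-trienoic acid, via lithium carboxylate 21 (not isolated)
Conditions: LiOH (1.1 equiv), THF/H2O (3:1), 0 °C; then 0.5 M HCl to pH 3, 0 °C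
Reagents that add atoms: lithium hydroxide [Li+].[OH-]
Why: Saponification distinguishes the two esters by size, since hydroxide attacks the ethyl ester carbonyl and leaves the hindered tert-butyl ester, and cold brief conditions protect the Z alkenes.

Step 11
Reactants: 11 tert-butyl (2E,6R)-6-(2-hydroxy-3-iodo-5-methoxyphenyl)hept-2-enoate; 22 (2E,4Z,6Z)-8-tert-butoxy-8-oxoocta-2,4,6-trienoic acid
Product: 23 8-tert-butyl 1-{2-iodo-4-methoxy-6-[(2R,5E)-7-tert-butoxy-7-oxohept-5-en-2-yl]phenyl} (2E,4Z,6Z)-octa-2,4,6-trienedioate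
Conditions: DCC, DMAP (20 mol %), CH2Cl2, 0 °C → rt
Reagents that add atoms: none
Why: Steglich esterification, in which the acylpyridinium derived from 22 acylates the hindered but iodine-acidified phenol and no alkene is touched.

Step 12
Reactants: 23 8-tert-butyl 1-{2-iodo-4-methoxy-6-[(2R,5E)-7-tert-butoxy-7-oxohept-5-en-2-yl]phenyl} (2E,4Z,6Z)-octa-2,4,6-trienedioate
Product: 27 tert-butyl (2Z,4Z,6E)-8-{2-hydroxy-5-methoxy-3-[(2R,5E)-7-tert-butoxy-7-oxohept-5-en-2-yl]phenyl}-8-oxoocta-2,4,6-trienoate, via aryllithium 24 (not isolated), via benzoxete lithium alkoxide 25 (not isolated), via lithium phenoxide 26 (not isolated)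
Conditions: n-BuLi (1.05 equiv), THF/Et2O/pentane (4:1:1), −100 °C; then AcOH, −100 °C → rt
Reagents that add atoms: none
Why: Iodine–lithium exchange, the fastest process available at −100 °C, turns the C–I carbon into the aryllithium 24, whose carbanion attacks the carbonyl of the ester on the neighbouring oxygen; the lithium alkoxide 25 then collapses by C–O cleavage to the chelated lithium phenoxide 26, which is protonated on quench. The closest known reaction type is the anionic Fries rearrangement of ortho-haloaryl esters (halogen–metal exchange-induced 1,3 O→C acyl migration, a Parham-type process). The only ring closed is the transient four-membered benzoxete ring of 25, formed by 4-exo-trig attack and opened again in the same step. No new stereocentre survives: the hemiketal carbon of 25 forms without control and is destroyed on ring opening, while the benzylic (R) centre and the four alkenes should stay untouched because no reversible conjugate addition intervenes. The step needs chemoselectivity (exchange before butyllithium adds to any of the three esters or the polyene), secured by the iodide, the low temperature and the hindered tert-butyl esters, and site selectivity (acyl to the ring carbon ortho to oxygen), secured by the position of iodine; the new ketone is shielded from further attack as the phenoxide chelate.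

Step 13
Reactants: 27 tert-butyl (2Z,4Z,6E)-8-{2-hydroxy-5-methoxy-3-[(2R,5E)-7-tert-butoxy-7-oxohept-5-en-2-yl]phenyl}-8-oxoocta-2,4,6-trienoate
Product: 28 (2Z,4Z,6E)-8-{3-[(2R,5E)-6-carboxyhex-5-en-2-yl]-2-hydroxy-5-methoxyphenyl}-8-oxoocta-2,4,6-trienoic acid
Conditions: CF3CO2H/CH2Cl2 (1:4), 0 °C, dark
Reagents that add atoms: none
Why: Acid-mediated E1 cleavage of both tert-butyl esters releases isobutene and the diacid, and the hydrogen-bonded phenol–ketone and the alkenes should tolerate brief cold acid.

Compound list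
1 | 4-methoxyphenol | COc1ccc(O)cc1 | starting material
2 | 1-methoxy-4-(methoxymethoxy)benzene | COCOc1ccc(OC)cc1 | intermediate
3 | [5-methoxy-2-(methoxymethoxy)phenyl]lithium | COCOc1ccc(OC)cc1[Li] | intermediate
4 | lithium trimethoxy[5-methoxy-2-(methoxymethoxy)phenyl]borate | [Li+].COCOc1ccc(OC)cc1[B-](OC)(OC)OC | intermediate
5 | [5-methoxy-2-(methoxymethoxy)phenyl]boronic acid | COCOc1ccc(OC)cc1B(O)O | intermediate
6 | (E)-pent-3-en-1-ol | C/C=C/CCO | starting material
7 | (4R)-4-[5-methoxy-2-(methoxymethoxy)phenyl]pentanal | COCOc1ccc(OC)cc1[C@H](C)CCC=O | intermediate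
8 | tert-butyl (triphenylphosphoranylidene)acetate | CC(C)(C)OC(=O)C=P(c1ccccc1)(c1ccccc1)c1ccccc1 | starting material
9 | tert-butyl (2E,6R)-6-[5-methoxy-2-(methoxymethoxy)phenyl]hept-2-enoate | COCOc1ccc(OC)cc1[C@H](C)CC/C=C/C(=O)OC(C)(C)C | intermediate
10 | tert-butyl (2E,6R)-6-(2-hydroxy-5-methoxyphenyl)hept-2-enoate | COc1ccc(O)c([C@H](C)CC/C=C/C(=O)OC(C)(C)C)c1 | intermediate
11 | tert-butyl (2E,6R)-6-(2-hydroxy-3-iodo-5-methoxyphenyl)hept-2-enoate | COc1cc(I)c(O)c([C@H](C)CC/C=C/C(=O)OC(C)(C)C)c1 | intermediate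
12 | furan | c1ccoc1 | starting material
13 | ethyl diazoacetate | CCOC(=O)C=[N+]=[N-] | starting material
14 | ethyl 2-oxabicyclo[3.1.0]hex-3-ene-6-carboxylate (ester exo, racemic) | CCOC(=O)C1C2C=COC12 | intermediate
15 | ethyl (2E,4Z)-6-oxohexa-2,4-dienoate | CCOC(=O)/C=C/C=C\C=O | intermediate
16 | diphenyl phosphite (diphenyl phosphonate) | O=[PH](Oc1ccccc1)Oc1ccccc1 | starting material
17 | tert-butyl bromoacetate | CC(C)(C)OC(=O)CBr | starting material
18 | tert-butyl (diphenoxyphosphoryl)acetate | CC(C)(C)OC(=O)CP(=O)(Oc1ccccc1)Oc1ccccc1 | intermediate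
19 | sodium salt of 18 (phosphonate carbanion) | [Na+].CC(C)(C)OC(=O)[CH-]P(=O)(Oc1ccccc1)Oc1ccccc1 | intermediate
20 | 1-tert-butyl 8-ethyl (2Z,4Z,6E)-octa-2,4,6-trienedioate | CCOC(=O)/C=C/C=C\C=C/C(=O)OC(C)(C)C | intermediate
21 | lithium (2E,4Z,6Z)-8-tert-butoxy-8-oxoocta-2,4,6-trienoate | [Li+].[O-]C(=O)/C=C/C=C\C=C/C(=O)OC(C)(C)C | intermediate
22 | (2E,4Z,6Z)-8-tert-butoxy-8-oxoocta-2,4,6-trienoic acid | OC(=O)/C=C/C=C\C=C/C(=O)OC(C)(C)C | intermediate
23 | 8-tert-butyl 1-{2-iodo-4-methoxy-6-[(2R,5E)-7-tert-butoxy-7-oxohept-5-en-2-yl]phenyl} (2E,4Z,6Z)-octa-2,4,6-trienedioate | COc1cc(I)c(OC(=O)/C=C/C=C\C=C/C(=O)OC(C)(C)C)c([C@H](C)CC/C=C/C(=O)OC(C)(C)C)c1 | intermediate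
24 | aryllithium from 23 (lithium in place of iodine) | COc1cc([Li])c(OC(=O)/C=C/C=C\C=C/C(=O)OC(C)(C)C)c([C@H](C)CC/C=C/C(=O)OC(C)(C)C)c1 | intermediate
25 | lithium 2H-benzoxet-2-olate adduct (hemiketal carbon of either configuration, carrying the trienyl chain) | COc1cc2c(c([C@H](C)CC/C=C/C(=O)OC(C)(C)C)c1)OC2(O[Li])/C=C/C=C\C=C/C(=O)OC(C)(C)C | intermediate
26 | lithium phenoxide of 27 | COc1cc(C(=O)/C=C/C=C\C=C/C(=O)OC(C)(C)C)c(O[Li])c([C@H](C)CC/C=C/C(=O)OC(C)(C)C)c1 | intermediate
27 | tert-butyl (2Z,4Z,6E)-8-{2-hydroxy-5-methoxy-3-[(2R,5E)-7-tert-butoxy-7-oxohept-5-en-2-yl]phenyl}-8-oxoocta-2,4,6-trienoate | COc1cc(C(=O)/C=C/C=C\C=C/C(=O)OC(C)(C)C)c(O)c([C@H](C)CC/C=C/C(=O)OC(C)(C)C)c1 | intermediate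
28 | (2Z,4Z,6E)-8-{3-[(2R,5E)-6-carboxyhex-5-en-2-yl]-2-hydroxy-5-methoxyphenyl}-8-oxoocta-2,4,6-trienoic acid | COc1cc(C(=O)/C=C/C=C\C=C/C(=O)O)c(O)c([C@H](C)CC/C=C/C(=O)O)c1 | target

Total step count: 13.
Longest linear sequence: 9 steps (steps 1–6, 11, 12, 13, from 4-methoxyphenol); the trienoic acid branch is steps 7–10.

Steps most likely to fail

Step 12 (key step). Butyllithium may add to an ester carbonyl or to the polyene before the exchange is complete, or the aryllithium may close in a conjugate 6-endo fashion onto the trienoate instead of transferring the acyl group. The fallback is an intermolecular palladium-catalysed acylation that sets out from 11 and returns at the target 28. Compound 11 is protected (MOMCl, i-Pr2NEt, CH2Cl2) as the methoxymethyl ether F1, and zinc insertion (Zn dust, LiCl, THF, 40 °C) gives the arylzinc iodide F2. Acid 22 is converted with 1-chloro-N,N,2-trimethylprop-1-en-1-amine (CH2Cl2, 0 °C) into the acid chloride F3. Negishi acylation of F3 with F2 (Pd(PPh3)4, zerovalent palladium, THF, 0 °C → rt) gives the protected aryl ketone F4. CF3CO2H/CH2Cl2 at 0 °C then removes the methoxymethyl group and both tert-butyl esters to give 28.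

Step 3. With the electron-rich, ortho-substituted boronic acid, aryl insertion may lose site selectivity (C3 against C4 of the alkenol) and facial selectivity may erode. The fallback sets out from 5 and returns at aldehyde 7. Suzuki–Miyaura coupling of 5 with vinyl bromide (Pd(PPh3)4, K2CO3, THF/H2O, 60 °C) gives the styrene F5. Nickel-catalysed asymmetric hydrovinylation (ethylene 1 atm, [(allyl)NiBr]2, chiral phosphoramidite ligand, Na[B(3,5-(CF3)2C6H3)4], CH2Cl2, −70 °C) gives the (R)-3-arylbutene F6. Linear-selective hydroformylation (Rh(acac)(CO)2, BiPhePhos, CO/H2 1:1, toluene, 60 °C) then delivers 7.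

Step 10. Hydroxide may add reversibly to the doubly activated triene and scramble the Z alkenes, or hydrolysis may be unselective. The fallback assembles the chain on the phenol oxygen, so that neither acid 22 nor the esterification of step 11 is needed; it sets out from 11 and returns at ester 23. Bromoacetyl bromide and pyridine (CH2Cl2, 0 °C) give the aryl bromoacetate F7. N,N′-Ditosylhydrazine and DBU (THF, 0 °C) give the aryl diazoacetate F8. Rh2(OAc)4 in neat furan gives, through the cyclopropane adduct F9, the aryl (2E,4Z)-6-oxohexa-2,4-dienoate F10. Z-selective Horner–Wadsworth–Emmons olefination with the sodium phosphonate 19 (from 18 and NaH, THF, −78 °C) then gives 23.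

Further compounds
F1 | step 12 | tert-butyl (2E,6R)-6-[3-iodo-5-methoxy-2-(methoxymethoxy)phenyl]hept-2-enoate | COc1cc(I)c(OCOC)c([C@H](C)CC/C=C/C(=O)OC(C)(C)C)c1
F2 | step 12 | arylzinc iodide from F1 (ZnI in place of I) | COc1cc([Zn]I)c(OCOC)c([C@H](C)CC/C=C/C(=O)OC(C)(C)C)c1
F3 | step 12 | tert-butyl (2Z,4Z,6E)-8-chloro-8-oxoocta-2,4,6-trienoate | ClC(=O)/C=C/C=C\C=C/C(=O)OC(C)(C)C
F4 | step 12 | tert-butyl (2Z,4Z,6E)-8-{5-methoxy-2-(methoxymethoxy)-3-[(2R,5E)-7-tert-butoxy-7-oxohept-5-en-2-yl]phenyl}-8-oxoocta-2,4,6-trienoate | COc1cc(C(=O)/C=C/C=C\C=C/C(=O)OC(C)(C)C)c(OCOC)c([C@H](C)CC/C=C/C(=O)OC(C)(C)C)c1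
F5 | step 3 | 2-ethenyl-4-methoxy-1-(methoxymethoxy)benzene | COc1ccc(OCOC)c(C=C)c1
F6 | step 3 | 2-[(2R)-but-3-en-2-yl]-4-methoxy-1-(methoxymethoxy)benzene | COc1ccc(OCOC)c([C@H](C)C=C)c1
F7 | step 10 | 2-iodo-4-methoxy-6-[(2R,5E)-7-tert-butoxy-7-oxohept-5-en-2-yl]phenyl bromoacetate | COc1cc(I)c(OC(=O)CBr)c([C@H](C)CC/C=C/C(=O)OC(C)(C)C)c1
F8 | step 10 | 2-iodo-4-methoxy-6-[(2R,5E)-7-tert-butoxy-7-oxohept-5-en-2-yl]phenyl diazoacetate | COc1cc(I)c(OC(=O)C=[N+]=[N-])c([C@H](C)CC/C=C/C(=O)OC(C)(C)C)c1
F9 | step 10 | 2-iodo-4-methoxy-6-[(2R,5E)-7-tert-butoxy-7-oxohept-5-en-2-yl]phenyl 2-oxabicyclo[3.1.0]hex-3-ene-6-carboxylate (ester exo, both ring diastereomers) | COc1cc(I)c(OC(=O)C2C3C=COC23)c([C@H](C)CC/C=C/C(=O)OC(C)(C)C)c1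
F10 | step 10 | 2-iodo-4-methoxy-6-[(2R,5E)-7-tert-butoxy-7-oxohept-5-en-2-yl]phenyl (2E,4Z)-6-oxohexa-2,4-dienoate | COc1cc(I)c(OC(=O)/C=C/C=C\C=O)c([C@H](C)CC/C=C/C(=O)OC(C)(C)C)c1
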